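**Remarks.** Ring atoms of the alcohol half are numbered as in 2‑benzoxepine (C1 lactone C=O, O2, C3, C4, C5, C5a, C6–C9, C9a). The sense of induction in step 1 is assigned from the enamine face‑shielding model. Compounds 9 and 10 are racemic and 11 is an epimer mixture at the two side‑chain centres; these centres are destroyed in step 7.

## Retrosynthetic overview

1. Feature used: the alcohol half (cyclohexane C5a–C9a fused to the seven‑membered lactone C1/O2/C3/C4/C5) equals the acid half (a 3‑(hydroxymethyl)cyclohex‑2‑enyl acrylate) plus CO2 at C9a and one O at C9. One cyclohexenylmethanol therefore serves as both halves.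
2. Key disconnection: the C9a–C1 bond, made by umpolung γ‑carboxylation of the ring allylic alcohol with CO2. This sets C9a and moves the ring alkene to the exocyclic C9=CH2.
3. Ring order after that: acyl–O2 closure of the seven‑membered lactone; OsO4 on C9=CH2 sets C9; the primary tosylate closes to a spiro‑oxirane that the unprotected acid half opens at CH2 (linking ester).
4. The common cyclohexenylmethanol comes from the vinyl spiro‑oxirane of (R)‑cryptone by Pd‑catalysed 1,4‑alkylation with a β‑nitro ester (acrylate β‑anion equivalent) and loss of HNO2 (side chain trans to isopropyl, E‑alkene).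
5. (R)‑Cryptone comes from an organocatalytic Michael addition and aldol condensation, so the cyclohexene ring is formed first and the lactone ring later.

Key step: step 9

## Route

Step 1
Reactants: 1 3‑methylbutanal; 2 but‑3‑en‑2‑one
Product: 3 (2R)‑5‑oxo‑2‑(propan‑2‑yl)hexanal
Conditions: (R)‑2‑(methoxydiphenylmethyl)pyrrolidine (5 mol%), ethyl 3,4‑dihydroxybenzoate (20 mol%), neat, 4 °C
Reagents that add atoms: none
Why: Enamine‑catalysed Michael addition, in which the E‑enamine of 1 adds to 2 from the face not shielded by the methoxydiphenylmethyl group, which with the (R)‑catalyst should give the (R)‑α‑stereocentre.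

Step 2
Reactants: 3 (2R)‑5‑oxo‑2‑(propan‑2‑yl)hexanal
Product: 4 (4R)‑4‑(propan‑2‑yl)cyclohex‑2‑en‑1‑one ((R)‑cryptone)
Conditions: 0.1 M aq. KOH, n‑Bu4NOH (cat.), Et2O/THF, reflux
Reagents that add atoms: none
Why: Intramolecular aldol condensation (6‑enolexo‑exo‑trig) of the methyl‑ketone enolate onto the aldehyde, under mild biphasic base so that the γ‑stereocentre should not epimerise through the dienolate.

Step 3
Reactants: 4 (4R)‑4‑(propan‑2‑yl)cyclohex‑2‑en‑1‑one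
Product: 5 (3S,6R)‑6‑(propan‑2‑yl)‑1‑oxaspiro[2.5]oct‑4‑ene
Conditions: Me3S+ I−, n‑BuLi, THF, −10 °C → rt; used crude
Reagents that add atoms: trimethylsulfonium iodide, C[S+](C)C.[I-]
Why: Corey–Chaykovsky epoxidation, in which the sulfonium ylide adds 1,2 to the enone and pseudoaxial attack on the half‑chair with pseudoequatorial isopropyl should place the oxirane oxygen trans to isopropyl (3S).

Step 4
Reactants: 6 3‑nitropropanoic acid; 7 2‑(trimethylsilyl)ethan‑1‑ol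
Product: 8 2‑(trimethylsilyl)ethyl 3‑nitropropanoate
Conditions: DCC, DMAP (5 mol%), CH2Cl2, 0 °C → rt
Reagents that add atoms: none
Why: Steglich esterification installs the fluoride‑labile 2‑(trimethylsilyl)ethyl ester needed for the late, selective release of one carboxyl group.

Step 5
Reactants: 8 2‑(trimethylsilyl)ethyl 3‑nitropropanoate
Product: 9 2‑(trimethylsilyl)ethyl 2‑(hydroxymethyl)‑3‑nitropropanoate (racemic)
Conditions: LDA (2.1 equiv), THF/DMPU, −78 °C; CH2O (gas, from cracked paraformaldehyde); AcOH, −78 °C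
Reagents that add atoms: formaldehyde, C=O
Why: Double deprotonation of a 3‑nitropropanoate gives a nitronate/enolate dianion that undergoes aldol addition to formaldehyde at the ester α‑carbon, and the low‑temperature acid quench avoids loss of HNO2.

Step 6
Reactants: 9 2‑(trimethylsilyl)ethyl 2‑(hydroxymethyl)‑3‑nitropropanoate
Product: 10 2‑(trimethylsilyl)ethyl 3‑nitro‑2‑{[(triethylsilyl)oxy]methyl}propanoate (racemic)
Conditions: TESCl, imidazole, CH2Cl2, 0 °C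
Reagents that add atoms: chlorotriethylsilane, CC[Si](Cl)(CC)CC
Why: Silylation of the primary alcohol gives an ether that should survive Pd(0), DBU and ZnEt2 but is cleaved by dilute acid or fluoride.

Step 7
Reactants: 5 (3S,6R)‑6‑(propan‑2‑yl)‑1‑oxaspiro[2.5]oct‑4‑ene; 10 2‑(trimethylsilyl)ethyl 3‑nitro‑2‑{[(triethylsilyl)oxy]methyl}propanoate
Product: 12 2‑(trimethylsilyl)ethyl (2E)‑3‑[(1R,6R)‑3‑(hydroxymethyl)‑6‑(propan‑2‑yl)cyclohex‑2‑en‑1‑yl]‑2‑{[(triethylsilyl)oxy]methyl}prop‑2‑enoate, via nitro adduct 11 (not isolated)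
Conditions: Pd2(dba)3·CHCl3 (2.5 mol%), PPh3 (10 mol%), THF, rt; then DBU (3 equiv), rt → 40 °C
Reagents that add atoms: none
Why: Tsuji–Trost alkylation under neutral conditions, in which Pd(0) opens the vinyl oxirane with inversion and the nitronate attacks the distal non‑quaternary allyl terminus anti to Pd (net retention, so the new C–C bond is trans to isopropyl), followed by E1cB loss of HNO2 to the E‑acrylate with the ester trans to the ring.

Step 8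
Reactants: 12 2‑(trimethylsilyl)ethyl (2E)‑3‑[(1R,6R)‑3‑(hydroxymethyl)‑6‑(propan‑2‑yl)cyclohex‑2‑en‑1‑yl]‑2‑{[(triethylsilyl)oxy]methyl}prop‑2‑enoate
Product: 13 (2E)‑2‑(hydroxymethyl)‑3‑[(1R,6R)‑3‑(hydroxymethyl)‑6‑(propan‑2‑yl)cyclohex‑2‑en‑1‑yl]prop‑2‑enoic acid
Conditions: TBAF (3 equiv), THF, 0 °C → rt; then 0.5 M HCl to pH 3
Reagents that add atoms: none
Why: Fluoride cleaves the TES ether and triggers β‑elimination of the 2‑(trimethylsilyl)ethyl ester, which leaves the stereocentres and the E‑alkene untouched.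

Step 9
Reactants: 12 2‑(trimethylsilyl)ethyl (2E)‑3‑[(1R,6R)‑3‑(hydroxymethyl)‑6‑(propan‑2‑yl)cyclohex‑2‑en‑1‑yl]‑2‑{[(triethylsilyl)oxy]methyl}prop‑2‑enoate
Product: 15 (1S,2S,3R)‑2‑{(1E)‑2‑(hydroxymethyl)‑3‑oxo‑3‑[2‑(trimethylsilyl)ethoxy]prop‑1‑en‑1‑yl}‑6‑methylidene‑3‑(propan‑2‑yl)cyclohexane‑1‑carboxylic acid, via triethylsilyl ether acid 14 (not isolated)
Conditions: PdCl2 (5 mol%), PPh3 (20 mol%), ZnEt2 (3.5 equiv), CO2 (1 atm), THF/hexane, rt → 40 °C; then 1 M HCl, THF, rt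
Reagents that add atoms: carbon dioxide, O=C=O
Why: Pd(0), formed from PdCl2/PPh3/ZnEt2, ionises the zinc alkoxide of the primary ring allylic alcohol to a π‑allylpalladium species, which transmetalates with ZnEt2 to a nucleophilic η1‑allylzinc that adds to CO2 through a six‑membered SE2′ transition state at the ring γ‑carbon, so the alkene moves to the exocyclic position; the acidic work‑up frees the acid and hydrolyses the TES ether. The closest known reaction type is the Pd‑catalysed, ZnEt2‑mediated branched‑selective carboxylation of allylic alcohols with CO2. The step closes no ring; it adds the one carbon (the future lactone C1) by which the alcohol half differs from the acid half and leaves the exocyclic methylene from which the C9 carbinol is made. The new stereocentre (C1 of 15, the future C9a) is controlled by the neighbouring ring carbon, since CO2 should enter the allylzinc face anti to the alkenyl side chain to give the trans diequatorial acid, which is also the more stable epimer. The step needs γ‑ over α‑carboxylation, which the primary η1‑allylzinc reacting by SE2′ secures, and it needs selectivity for the ring allylic alcohol, which the poor leaving ability of the side‑chain silyl ether and the E‑geometry (ester carbonyl held out of reach of the allylzinc) secure.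

Step 10
Reactants: 15 (1S,2S,3R)‑2‑{(1E)‑2‑(hydroxymethyl)‑3‑oxo‑3‑[2‑(trimethylsilyl)ethoxy]prop‑1‑en‑1‑yl}‑6‑methylidene‑3‑(propan‑2‑yl)cyclohexane‑1‑carboxylic acid
Product: 16 2‑(trimethylsilyl)ethyl (5aS,6R,9aS)‑9‑methylidene‑1‑oxo‑6‑(propan‑2‑yl)‑1,3,5a,6,7,8,9,9a‑octahydro‑2‑benzoxepine‑4‑carboxylate
Conditions: 2‑methyl‑6‑nitrobenzoic anhydride (1.3 equiv), DMAP (0.2 equiv), Et3N (3 equiv), CH2Cl2 (2 mM), rt, slow addition
Reagents that add atoms: none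
Why: Shiina lactonisation, in which the mixed anhydride is attacked by the only hydroxyl (the CH2OH cis to the ring) to close the trans‑fused seven‑membered lactone by 7‑exo‑trig acyl substitution, with slow addition and catalytic DMAP to limit epimerisation or conjugation of the β,γ‑unsaturated acyl group.

Step 11
Reactants: 16 2‑(trimethylsilyl)ethyl (5aS,6R,9aS)‑9‑methylidene‑1‑oxo‑6‑(propan‑2‑yl)‑1,3,5a,6,7,8,9,9a‑octahydro‑2‑benzoxepine‑4‑carboxylate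
Product: 17 2‑(trimethylsilyl)ethyl (5aS,6R,9S,9aS)‑9‑hydroxy‑9‑(hydroxymethyl)‑1‑oxo‑6‑(propan‑2‑yl)‑1,3,5a,6,7,8,9,9a‑octahydro‑2‑benzoxepine‑4‑carboxylate
Conditions: OsO4 (2 mol%), NMO (1.2 equiv), acetone/H2O, 0 °C; aq. Na2SO3; used at once
Reagents that add atoms: osmium tetroxide, O=[Os](=O)(=O)=O; 4‑methylmorpholine N‑oxide, C[N+]1([O-])CCOCC1; water, O
Why: Upjohn dihydroxylation, in which OsO4 prefers the electron‑neutral exocyclic 1,1‑disubstituted alkene over the conjugated ester alkene and, as a bulky reagent, should attack the methylenecyclohexane from the equatorial direction to give the equatorial tertiary OH and the axial CH2OH (9S).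

Step 12
Reactants: 17 2‑(trimethylsilyl)ethyl (5aS,6R,9S,9aS)‑9‑hydroxy‑9‑(hydroxymethyl)‑1‑oxo‑6‑(propan‑2‑yl)‑1,3,5a,6,7,8,9,9a‑octahydro‑2‑benzoxepine‑4‑carboxylate
Product: 18 2‑(trimethylsilyl)ethyl (5aS,6R,9S,9aS)‑9‑hydroxy‑9‑{[(4‑methylbenzenesulfonyl)oxy]methyl}‑1‑oxo‑6‑(propan‑2‑yl)‑1,3,5a,6,7,8,9,9a‑octahydro‑2‑benzoxepine‑4‑carboxylate
Conditions: TsCl (1.3 equiv), pyridine, CH2Cl2, 0 °C
Reagents that add atoms: 4‑methylbenzenesulfonyl chloride, Cc1ccc(cc1)S(Cl)(=O)=O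
Why: Selective sulfonylation of the primary hydroxyl, since the tertiary C9–OH is inert to TsCl/pyridine and the short reaction at 0 °C limits acyl transfer from the lactone to the neighbouring CH2OH.

Step 13
Reactants: 18 2‑(trimethylsilyl)ethyl (5aS,6R,9S,9aS)‑9‑hydroxy‑9‑{[(4‑methylbenzenesulfonyl)oxy]methyl}‑1‑oxo‑6‑(propan‑2‑yl)‑1,3,5a,6,7,8,9,9a‑octahydro‑2‑benzoxepine‑4‑carboxylate; 13 (2E)‑2‑(hydroxymethyl)‑3‑[(1R,6R)‑3‑(hydroxymethyl)‑6‑(propan‑2‑yl)cyclohex‑2‑en‑1‑yl]prop‑2‑enoic acid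
Product: 20 2‑(trimethylsilyl)ethyl (5aS,6R,9S,9aS)‑9‑hydroxy‑9‑[({(2E)‑2‑(hydroxymethyl)‑3‑[(1R,6R)‑3‑(hydroxymethyl)‑6‑(propan‑2‑yl)cyclohex‑2‑en‑1‑yl]prop‑2‑enoyl}oxy)methyl]‑1‑oxo‑6‑(propan‑2‑yl)‑1,3,5a,6,7,8,9,9a‑octahydro‑2‑benzoxepine‑4‑carboxylate, via spiro‑oxirane 19 (not isolated)
Conditions: 13 (1.5 equiv), Cs2CO3 (2.0 equiv), DMF, rt → 60 °C
Reagents that add atoms: none
Why: Base closes the β‑hydroxy tosylate to the spiro‑oxirane (Williamson‑type 3‑exo‑tet) and the caesium carboxylate of 13 opens it by SN2 at the CH2 carbon, so the C9–O bond keeps its configuration and the carboxylate, not the two allylic hydroxyls of 13, is the nucleophile.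

Step 14
Reactants: 20 2‑(trimethylsilyl)ethyl ester of the target
Product: 21 (5aS,6R,9S,9aS)‑9‑hydroxy‑9‑[({(2E)‑2‑(hydroxymethyl)‑3‑[(1R,6R)‑3‑(hydroxymethyl)‑6‑(propan‑2‑yl)cyclohex‑2‑en‑1‑yl]prop‑2‑enoyl}oxy)methyl]‑1‑oxo‑6‑(propan‑2‑yl)‑1,3,5a,6,7,8,9,9a‑octahydro‑2‑benzoxepine‑4‑carboxylic acid (CNP0361406.2)
Conditions: TASF (3 equiv), DMF, 0 °C → rt; then dilute HCl to pH 3–4
Reagents that add atoms: none
Why: Fluoride‑induced β‑elimination of the 2‑(trimethylsilyl)ethyl ester releases the acrylic acid under non‑hydrolytic conditions that should leave the lactone, the linking ester and the β‑hydroxy lactone unit intact.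

## Compound list

1 | 3‑methylbutanal | CC(C)CC=O | starting material
2 | but‑3‑en‑2‑one | CC(=O)C=C | starting material
3 | (2R)‑5‑oxo‑2‑(propan‑2‑yl)hexanal | CC(C)[C@H](C=O)CCC(C)=O | intermediate
4 | (4R)‑4‑(propan‑2‑yl)cyclohex‑2‑en‑1‑one | CC(C)[C@H]1CCC(=O)C=C1 | intermediate
5 | (3S,6R)‑6‑(propan‑2‑yl)‑1‑oxaspiro[2.5]oct‑4‑ene | CC(C)[C@H]1CC[C@@]2(CO2)C=C1 | intermediate
6 | 3‑nitropropanoic acid | O=C(O)CC[N+](=O)[O-] | starting material
7 | 2‑(trimethylsilyl)ethan‑1‑ol | C[Si](C)(C)CCO | starting material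
8 | 2‑(trimethylsilyl)ethyl 3‑nitropropanoate | C[Si](C)(C)CCOC(=O)CC[N+](=O)[O-] | intermediate
9 | 2‑(trimethylsilyl)ethyl 2‑(hydroxymethyl)‑3‑nitropropanoate (racemic) | C[Si](C)(C)CCOC(=O)C(CO)C[N+](=O)[O-] | intermediate
10 | 2‑(trimethylsilyl)ethyl 3‑nitro‑2‑{[(triethylsilyl)oxy]methyl}propanoate (racemic) | CC[Si](CC)(CC)OCC(C[N+](=O)[O-])C(=O)OCC[Si](C)(C)C | intermediate
11 | 2‑(trimethylsilyl)ethyl 3‑[(1R,6R)‑3‑(hydroxymethyl)‑6‑(propan‑2‑yl)cyclohex‑2‑en‑1‑yl]‑3‑nitro‑2‑{[(triethylsilyl)oxy]methyl}propanoate (epimer mixture at C2 and C3 of the chain) | [O-][N+](=O)C(C(CO[Si](CC)(CC)CC)C(=O)OCC[Si](C)(C)C)[C@H]1C=C(CO)CC[C@@H]1C(C)C | intermediate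
12 | 2‑(trimethylsilyl)ethyl (2E)‑3‑[(1R,6R)‑3‑(hydroxymethyl)‑6‑(propan‑2‑yl)cyclohex‑2‑en‑1‑yl]‑2‑{[(triethylsilyl)oxy]methyl}prop‑2‑enoate | C[Si](C)(C)CCOC(=O)/C(=C/[C@H]1C=C(CO)CC[C@@H]1C(C)C)CO[Si](CC)(CC)CC | intermediate
13 | (2E)‑2‑(hydroxymethyl)‑3‑[(1R,6R)‑3‑(hydroxymethyl)‑6‑(propan‑2‑yl)cyclohex‑2‑en‑1‑yl]prop‑2‑enoic acid | OC(=O)/C(=C/[C@H]1C=C(CO)CC[C@@H]1C(C)C)CO | intermediate
14 | (1S,2S,3R)‑6‑methylidene‑3‑(propan‑2‑yl)‑2‑[(1E)‑3‑oxo‑2‑{[(triethylsilyl)oxy]methyl}‑3‑[2‑(trimethylsilyl)ethoxy]prop‑1‑en‑1‑yl]cyclohexane‑1‑carboxylic acid (formed as its zinc carboxylate) | CC(C)[C@H]1CCC(=C)[C@@H](C(=O)O)[C@@H]1/C=C(\CO[Si](CC)(CC)CC)C(=O)OCC[Si](C)(C)C | intermediate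
15 | (1S,2S,3R)‑2‑{(1E)‑2‑(hydroxymethyl)‑3‑oxo‑3‑[2‑(trimethylsilyl)ethoxy]prop‑1‑en‑1‑yl}‑6‑methylidene‑3‑(propan‑2‑yl)cyclohexane‑1‑carboxylic acid | CC(C)[C@H]1CCC(=C)[C@@H](C(=O)O)[C@@H]1/C=C(\CO)C(=O)OCC[Si](C)(C)C | intermediate
16 | 2‑(trimethylsilyl)ethyl (5aS,6R,9aS)‑9‑methylidene‑1‑oxo‑6‑(propan‑2‑yl)‑1,3,5a,6,7,8,9,9a‑octahydro‑2‑benzoxepine‑4‑carboxylate | CC(C)[C@H]1CCC(=C)[C@H]2C(=O)OCC(C(=O)OCC[Si](C)(C)C)=C[C@H]12 | intermediate
17 | 2‑(trimethylsilyl)ethyl (5aS,6R,9S,9aS)‑9‑hydroxy‑9‑(hydroxymethyl)‑1‑oxo‑6‑(propan‑2‑yl)‑1,3,5a,6,7,8,9,9a‑octahydro‑2‑benzoxepine‑4‑carboxylate | CC(C)[C@H]1CC[C@@](O)(CO)[C@H]2C(=O)OCC(C(=O)OCC[Si](C)(C)C)=C[C@H]12 | intermediate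
18 | 2‑(trimethylsilyl)ethyl (5aS,6R,9S,9aS)‑9‑hydroxy‑9‑{[(4‑methylbenzenesulfonyl)oxy]methyl}‑1‑oxo‑6‑(propan‑2‑yl)‑1,3,5a,6,7,8,9,9a‑octahydro‑2‑benzoxepine‑4‑carboxylate | CC(C)[C@H]1CC[C@@](O)(COS(=O)(=O)c3ccc(C)cc3)[C@H]2C(=O)OCC(C(=O)OCC[Si](C)(C)C)=C[C@H]12 | intermediate
19 | 2‑(trimethylsilyl)ethyl (5aS,6R,9S,9aS)‑1‑oxo‑6‑(propan‑2‑yl)‑3,5a,6,7,8,9a‑hexahydro‑1H‑spiro[2‑benzoxepine‑9,2′‑oxirane]‑4‑carboxylate | CC(C)[C@H]1CC[C@@]3(CO3)[C@H]2C(=O)OCC(C(=O)OCC[Si](C)(C)C)=C[C@H]12 | intermediate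
20 | 2‑(trimethylsilyl)ethyl (5aS,6R,9S,9aS)‑9‑hydroxy‑9‑[({(2E)‑2‑(hydroxymethyl)‑3‑[(1R,6R)‑3‑(hydroxymethyl)‑6‑(propan‑2‑yl)cyclohex‑2‑en‑1‑yl]prop‑2‑enoyl}oxy)methyl]‑1‑oxo‑6‑(propan‑2‑yl)‑1,3,5a,6,7,8,9,9a‑octahydro‑2‑benzoxepine‑4‑carboxylate | CC(C)[C@H]1CC[C@@](O)(COC(=O)/C(=C/[C@H]3C=C(CO)CC[C@@H]3C(C)C)CO)[C@H]2C(=O)OCC(C(=O)OCC[Si](C)(C)C)=C[C@H]12 | intermediate
21 | (5aS,6R,9S,9aS)‑9‑hydroxy‑9‑[({(2E)‑2‑(hydroxymethyl)‑3‑[(1R,6R)‑3‑(hydroxymethyl)‑6‑(propan‑2‑yl)cyclohex‑2‑en‑1‑yl]prop‑2‑enoyl}oxy)methyl]‑1‑oxo‑6‑(propan‑2‑yl)‑1,3,5a,6,7,8,9,9a‑octahydro‑2‑benzoxepine‑4‑carboxylic acid | CC(C)[C@H]1CC[C@@](O)(COC(=O)/C(=C/[C@H]2C=C(CO)CC[C@@H]2C(C)C)CO)[C@H]2C(=O)OCC(C(=O)O)=C[C@H]12 | target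

## Step count and risks

Total step count: 14. Longest linear sequence: 10 steps (steps 1–3, 7, 9–14; the branch through steps 4–6 is equally long).

**Step 9 (key step).** The allylzinc may be protonated instead of carboxylated, giving the deoxygenated alkene. Carboxylation may also occur at the α‑carbon, or with poor facial selectivity at the ring carbon. The hindered γ‑position next to the side chain could slow the CO2 capture.
Fallback, from 12 back to 14: Appel bromination (CBr4, PPh3) should give 2‑(trimethylsilyl)ethyl (2E)‑3‑[(1S,6R)‑3‑(bromomethyl)‑6‑(propan‑2‑yl)cyclohex‑2‑en‑1‑yl]‑2‑{[(triethylsilyl)oxy]methyl}prop‑2‑enoate F1. An indium‑mediated Barbier reaction of F1 with aqueous formaldehyde (γ‑selective, tolerant of esters and water) should give the homoallylic alcohol 2‑(trimethylsilyl)ethyl (2E)‑3‑[(1S,2S,6R)‑2‑(hydroxymethyl)‑3‑methylidene‑6‑(propan‑2‑yl)cyclohexyl]‑2‑{[(triethylsilyl)oxy]methyl}prop‑2‑enoate F2, with the same facial sense as the carboxylation. Dess–Martin oxidation to the aldehyde 2‑(trimethylsilyl)ethyl (2E)‑3‑[(1S,2S,6R)‑2‑formyl‑3‑methylidene‑6‑(propan‑2‑yl)cyclohexyl]‑2‑{[(triethylsilyl)oxy]methyl}prop‑2‑enoate F3 and Pinnick oxidation then give acid 14, which rejoins the route at the acidic work‑up of step 9.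

**Step 7.** C–C bond formation between two hindered secondary carbons may be slow. The π‑allyl complex could then undergo β‑hydride elimination to dienes, or the nitronate could be O‑alkylated. Stereospecificity could be lost if 5 is a diastereomer mixture and the π‑allyl complexes do not equilibrate.
Fallback, from 5 back to 12: Pd(0)‑catalysed alkylation with nitromethane (a small pronucleophile, same net retention) should give [(3R,4R)‑3‑(nitromethyl)‑4‑(propan‑2‑yl)cyclohex‑1‑en‑1‑yl]methanol F4. A TiCl3‑mediated Nef reaction of its nitronate should give (1R,6R)‑3‑(hydroxymethyl)‑6‑(propan‑2‑yl)cyclohex‑2‑ene‑1‑carbaldehyde F5. Separately, commercial diethyl (2‑hydroxyethyl)phosphonate is silylated to diethyl {2‑[(triethylsilyl)oxy]ethyl}phosphonate F6, and its lithium carbanion is acylated with 2‑(trimethylsilyl)ethyl 4‑nitrophenyl carbonate to 2‑(trimethylsilyl)ethyl 2‑(diethoxyphosphoryl)‑3‑[(triethylsilyl)oxy]propanoate F7. Horner–Wadsworth–Emmons olefination of F5 with F7 under Masamune–Roush conditions (LiCl, DBU) should give 12, with the E‑isomer expected to predominate.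

**Step 13.** SN2 opening at the neopentyl‑type oxirane carbon by a weak carboxylate nucleophile may be slow. Heating with base could then cause E1cB opening of the oxirane towards the lactone α‑carbon, or acyl migration and translactonisation.
Fallback, from 13 and 17 back to 21: exhaustive silylation of 13 (TESCl, imidazole; the silyl ester is hydrolysed on work‑up) should give (2E)‑3‑[(1R,6R)‑6‑(propan‑2‑yl)‑3‑{[(triethylsilyl)oxy]methyl}cyclohex‑2‑en‑1‑yl]‑2‑{[(triethylsilyl)oxy]methyl}prop‑2‑enoic acid F8. Yamaguchi esterification of F8 with the primary hydroxyl of diol 17 should give the fully protected ester 2‑(trimethylsilyl)ethyl (5aS,6R,9S,9aS)‑9‑hydroxy‑1‑oxo‑6‑(propan‑2‑yl)‑9‑[({(2E)‑3‑[(1R,6R)‑6‑(propan‑2‑yl)‑3‑{[(triethylsilyl)oxy]methyl}cyclohex‑2‑en‑1‑yl]‑2‑{[(triethylsilyl)oxy]methyl}prop‑2‑enoyl}oxy)methyl]‑1,3,5a,6,7,8,9,9a‑octahydro‑2‑benzoxepine‑4‑carboxylate F9. Global desilylation of F9 with TASF removes both TES ethers and the 2‑(trimethylsilyl)ethyl ester to give 21.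

## Further compounds

F1 | step 9 | 2‑(trimethylsilyl)ethyl (2E)‑3‑[(1S,6R)‑3‑(bromomethyl)‑6‑(propan‑2‑yl)cyclohex‑2‑en‑1‑yl]‑2‑{[(triethylsilyl)oxy]methyl}prop‑2‑enoate | C[Si](C)(C)CCOC(=O)/C(=C/[C@H]1C=C(CBr)CC[C@@H]1C(C)C)CO[Si](CC)(CC)CC
F2 | step 9 | 2‑(trimethylsilyl)ethyl (2E)‑3‑[(1S,2S,6R)‑2‑(hydroxymethyl)‑3‑methylidene‑6‑(propan‑2‑yl)cyclohexyl]‑2‑{[(triethylsilyl)oxy]methyl}prop‑2‑enoate | CC(C)[C@H]1CCC(=C)[C@@H](CO)[C@@H]1/C=C(\CO[Si](CC)(CC)CC)C(=O)OCC[Si](C)(C)C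
F3 | step 9 | 2‑(trimethylsilyl)ethyl (2E)‑3‑[(1S,2S,6R)‑2‑formyl‑3‑methylidene‑6‑(propan‑2‑yl)cyclohexyl]‑2‑{[(triethylsilyl)oxy]methyl}prop‑2‑enoate | CC(C)[C@H]1CCC(=C)[C@@H](C=O)[C@@H]1/C=C(\CO[Si](CC)(CC)CC)C(=O)OCC[Si](C)(C)C
F4 | step 7 | [(3R,4R)‑3‑(nitromethyl)‑4‑(propan‑2‑yl)cyclohex‑1‑en‑1‑yl]methanol | [O-][N+](=O)C[C@H]1C=C(CO)CC[C@@H]1C(C)C
F5 | step 7 | (1R,6R)‑3‑(hydroxymethyl)‑6‑(propan‑2‑yl)cyclohex‑2‑ene‑1‑carbaldehyde | O=C[C@H]1C=C(CO)CC[C@@H]1C(C)C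
F6 | step 7 | diethyl {2‑[(triethylsilyl)oxy]ethyl}phosphonate | CCOP(=O)(CCO[Si](CC)(CC)CC)OCC
F7 | step 7 | 2‑(trimethylsilyl)ethyl 2‑(diethoxyphosphoryl)‑3‑[(triethylsilyl)oxy]propanoate | CCOP(=O)(OCC)C(CO[Si](CC)(CC)CC)C(=O)OCC[Si](C)(C)C
F8 | step 13 | (2E)‑3‑[(1R,6R)‑6‑(propan‑2‑yl)‑3‑{[(triethylsilyl)oxy]methyl}cyclohex‑2‑en‑1‑yl]‑2‑{[(triethylsilyl)oxy]methyl}prop‑2‑enoic acid | OC(=O)/C(=C/[C@H]1C=C(CO[Si](CC)(CC)CC)CC[C@@H]1C(C)C)CO[Si](CC)(CC)CC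
F9 | step 13 | 2‑(trimethylsilyl)ethyl (5aS,6R,9S,9aS)‑9‑hydroxy‑1‑oxo‑6‑(propan‑2‑yl)‑9‑[({(2E)‑3‑[(1R,6R)‑6‑(propan‑2‑yl)‑3‑{[(triethylsilyl)oxy]methyl}cyclohex‑2‑en‑1‑yl]‑2‑{[(triethylsilyl)oxy]methyl}prop‑2‑enoyl}oxy)methyl]‑1,3,5a,6,7,8,9,9a‑octahydro‑2‑benzoxepine‑4‑carboxylate | CC(C)[C@H]1CC[C@@](O)(COC(=O)/C(=C/[C@H]3C=C(CO[Si](CC)(CC)CC)CC[C@@H]3C(C)C)CO[Si](CC)(CC)CC)[C@H]2C(=O)OCC(C(=O)OCC[Si](C)(C)C)=C[C@H]12
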